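## Retrosynthetic overview
1. The last bond made is the aryl C4–OH of ring A, by lithiation, borylation and oxidation of the C–H between the two OMe groups. Ring A therefore travels as a plain 3,5-dimethoxyphenyl group that needs no protection and cannot form a quinone methide.
2. Ring C is the only ring made; rings A and B are bought. It closes at C7'–C2 by Friedel–Crafts attack of ring A on the guaiacyl benzylic cation, and the substrate sets C7' trans to the C8' methyl.
3. C7'–C1' comes from an aryllithium addition to an aldehyde. C7–C1 comes from a Weinreb ketone synthesis followed by benzylic hydrogenolysis.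
4. Key step: acyl C–N bond formation. A catalytic enantioselective opening of meso cis-2,3-dimethylsuccinic anhydride with MeNHOMe tells the two carbonyls (future C7 and C7') apart and so fixes C8 and C8' in absolute terms.
5. The cis (erythro) C8/C8' pair comes from syn hydrogenation of 2,3-dimethylmaleic anhydride.

Assumption: lignan numbering is used (C7, C8 on the ring A side, primed atoms on the ring B side). The cinchona catalysts of step 2 and of its fallback are each defined as the pseudo-enantiomer that gives the (2R,3S) product drawn.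

## Route

Step 1
Reactants: 1 2,3-dimethylmaleic anhydride
Product: 2 cis-2,3-dimethylsuccinic anhydride [(3R,4S)-3,4-dimethyloxolane-2,5-dione; meso]
Conditions: H2 (4 bar), 10% Pd/C, EtOAc, rt; recrystallise
Reagents that add atoms: none
Why: Heterogeneous catalytic hydrogenation delivers both hydrogens to one face of the flat ring alkene (syn addition), so the two methyl groups end up cis, which is the erythro C8/C8' relationship of the target in a still meso compound.

Step 2
Reactants: 2 cis-2,3-dimethylsuccinic anhydride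
Product: 3 (2R,3S)-4-[methoxy(methyl)amino]-2,3-dimethyl-4-oxobutanoic acid
Conditions: MeNHOMe (free base, 1.5 equiv, added over 12 h), N-(9-deoxy-epi-quinin-9-yl)- or N-(9-deoxy-epi-quinidin-9-yl)-3,5-bis(trifluoromethyl)benzenesulfonamide (10 mol %, pseudo-enantiomer selected for the 2R,3S acid), MTBE (0.05 M), −40 °C; 1 M HCl wash
Reagents that add atoms: N,O-dimethylhydroxylamine, CNOC
Why: Proposed new method: organocatalytic enantioselective desymmetrising aminolysis of a meso succinic anhydride with an N,O-dialkylhydroxylamine, which forms the acyl C–N bond and fixes C8 (S in 3) and C8' (R) by choosing one of the two enantiotopic carbonyls; the sulfonamide N–H of the bifunctional cinchona catalyst hydrogen-bonds to one carbonyl while the quinuclidine nitrogen takes the N–H proton of the attacking amine as a general base inside the chiral pocket; MeNHOMe suits this because it is weakly basic (conjugate acid pKa about 4.8, so the product acid does not tie it up), should react only slowly without catalyst at −40 °C under dilution and slow addition, and gives a tertiary amide that cannot close to an imide and so cannot return to a meso compound; the closest known reaction type is the cinchona-catalysed alcoholysis (also thiolysis and aminolysis with primary amines) of cyclic meso anhydrides, which works on this very anhydride with methanol.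

Step 3
Reactants: 3 (2R,3S)-4-[methoxy(methyl)amino]-2,3-dimethyl-4-oxobutanoic acid; 4 1-bromo-3,5-dimethoxybenzene
Product: 6 (2R,3S)-4-(3,5-dimethoxyphenyl)-2,3-dimethyl-4-oxobutanoic acid, via 3,5-dimethoxyphenylmagnesium bromide 5 (not isolated)
Conditions: 4 (2.4 equiv), Mg, THF, 40 °C; then 3, THF, −20 °C → rt; 1 M HCl
Reagents that add atoms: none
Why: Weinreb ketone synthesis: the first equivalent of Grignard reagent makes the inert magnesium carboxylate and the second adds to the amide to give a chelated tetrahedral adduct that collapses only on quench, so there is no over-addition and the ketone never meets base, which keeps C8 intact.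

Step 4
Reactants: 6 (2R,3S)-4-(3,5-dimethoxyphenyl)-2,3-dimethyl-4-oxobutanoic acid
Product: 8 (2R,3R)-4-(3,5-dimethoxyphenyl)-2,3-dimethylbutanoic acid, via benzylic lactone 7 (not isolated)
Conditions: H2 (5 bar), 10% Pd/C, AcOH, H2SO4 (0.1 equiv), rt → 40 °C
Reagents that add atoms: none
Why: Catalytic benzylic hydrogenolysis: the aryl ketone is reduced to the alcohol, which lactonises, and the benzylic C–O bond is then cleaved on palladium; near room temperature with only catalytic acid, enolisation is far slower than reduction, so C8 and C8' are carried through unchanged (the descriptor at C8 changes only by priority).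

Step 5
Reactants: 8 (2R,3R)-4-(3,5-dimethoxyphenyl)-2,3-dimethylbutanoic acid
Product: 10 (2R,3R)-4-(3,5-dimethoxyphenyl)-2,3-dimethylbutanal, via acyl imidazolide 9 (not isolated)
Conditions: 1,1'-carbonyldiimidazole (1.15 equiv), CH2Cl2, rt; then i-Bu2AlH (2.2 equiv), −78 °C; aq potassium sodium tartrate; used crude
Reagents that add atoms: none
Why: Acyl imidazolide formation and partial hydride reduction stop at the aldehyde because the tetrahedral aluminium adduct survives until the quench, and the low temperature and neutral work-up protect the α-centre C8'.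

Step 6
Reactants: 10 (2R,3R)-4-(3,5-dimethoxyphenyl)-2,3-dimethylbutanal; 11 4-bromo-2-methoxyphenol
Product: 14 4-[(1R,2R,3R)-6,8-dimethoxy-2,3-dimethyl-1,2,3,4-tetrahydronaphthalen-1-yl]-2-methoxyphenol, via dilithio phenolate 12 (not isolated), via benzylic carbinol 13 (not isolated)
Conditions: 11 (1.6 equiv), n-BuLi (1.6 equiv), THF, −78 °C; t-BuLi (3.2 equiv), −78 °C; 10, −78 °C; then CF3CO2H (20 equiv), CH2Cl2, −78 → 0 °C
Reagents that add atoms: none
Why: Bromine–lithium exchange on the lithium phenolate and 1,2-addition give a p-hydroxybenzylic alcohol that acid ionises to the protonated p-quinone methide, and intramolecular Friedel–Crafts alkylation at the ring A carbon ortho and para to the two methoxy groups (both ortho carbons are equivalent) closes ring C; C7' is set by the substrate, because the half-chair transition state places ring B pseudo-axial, away from the peri methoxy group and anti to the C8' methyl, giving the 7',8'-trans, 8,8'-cis (7'R) product.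

Step 7
Reactants: 14 4-[(1R,2R,3R)-6,8-dimethoxy-2,3-dimethyl-1,2,3,4-tetrahydronaphthalen-1-yl]-2-methoxyphenol
Product: 17 (−)-(7'R,8R,8'R)-4,4'-dihydroxy-3,3',5-trimethoxy-2,7'-cyclolignan, via dilithio arene 15 (not isolated), via aryl boronate 16 (not isolated)
Conditions: n-BuLi (3 equiv), TMEDA, THF, 0 °C → rt; B(OMe)3, −78 °C → rt; AcOH, 30% aq H2O2, 0 °C
Reagents that add atoms: hydrogen peroxide, OO
Why: Directed ortho-metalation, borylation and oxidation: deprotonating the phenol shuts ring B down, the C–H flanked by two methoxy groups is the most acidic and doubly coordinated site, and borate trapping followed by the peroxide-induced aryl shift from boron to oxygen installs the C4–O bond without touching a stereocentre.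

## Compound list
1 | 2,3-dimethylmaleic anhydride (3,4-dimethylfuran-2,5-dione) | CC1=C(C)C(=O)OC1=O | starting material
2 | cis-2,3-dimethylsuccinic anhydride, (3R,4S)-3,4-dimethyloxolane-2,5-dione, meso | O=C1[C@@H](C)[C@H](C(=O)O1)C | intermediate
3 | (2R,3S)-4-[methoxy(methyl)amino]-2,3-dimethyl-4-oxobutanoic acid | CON(C)C(=O)[C@@H](C)[C@H](C(=O)O)C | intermediate
4 | 1-bromo-3,5-dimethoxybenzene | COc1cc(Br)cc(OC)c1 | starting material
5 | 3,5-dimethoxyphenylmagnesium bromide | COc1cc([Mg]Br)cc(OC)c1 | intermediate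
6 | (2R,3S)-4-(3,5-dimethoxyphenyl)-2,3-dimethyl-4-oxobutanoic acid | COc1cc(cc(OC)c1)C(=O)[C@@H](C)[C@H](C(=O)O)C | intermediate
7 | (3R,4S)-5-(3,5-dimethoxyphenyl)-3,4-dimethyloxolan-2-one, both C5 epimers | COc1cc(cc(OC)c1)C2[C@@H](C)[C@H](C(=O)O2)C | intermediate
8 | (2R,3R)-4-(3,5-dimethoxyphenyl)-2,3-dimethylbutanoic acid | COc1cc(cc(OC)c1)C[C@@H](C)[C@H](C(=O)O)C | intermediate
9 | 1-[(2R,3R)-4-(3,5-dimethoxyphenyl)-2,3-dimethylbutanoyl]imidazole | COc1cc(cc(OC)c1)C[C@@H](C)[C@H](C(=O)n1ccnc1)C | intermediate
10 | (2R,3R)-4-(3,5-dimethoxyphenyl)-2,3-dimethylbutanal | COc1cc(cc(OC)c1)C[C@@H](C)[C@H](C=O)C | intermediate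
11 | 4-bromo-2-methoxyphenol | COc1cc(Br)ccc1O | starting material
12 | lithium 4-lithio-2-methoxyphenolate | COc1cc([Li])ccc1O[Li] | intermediate
13 | (2R,3R)-4-(3,5-dimethoxyphenyl)-1-(4-hydroxy-3-methoxyphenyl)-2,3-dimethylbutan-1-ol, both C1 epimers | COc1cc(cc(OC)c1)C[C@@H](C)[C@H](C(O)c1ccc(O)c(OC)c1)C | intermediate
14 | 4-[(1R,2R,3R)-6,8-dimethoxy-2,3-dimethyl-1,2,3,4-tetrahydronaphthalen-1-yl]-2-methoxyphenol | COc1cc([C@@H]2c3c(cc(OC)cc3OC)C[C@@H](C)[C@H]2C)ccc1O | intermediate
15 | lithium phenolate of 14 lithiated at C7 of the tetralin (between the two OMe groups), (1R,2R,3R) | COc1cc([C@@H]2c3c(cc(OC)c([Li])c3OC)C[C@@H](C)[C@H]2C)ccc1O[Li] | intermediate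
16 | dimethyl boronate at C7 of the tetralin, lithium phenolate, (1R,2R,3R) | COc1cc([C@@H]2c3c(cc(OC)c(B(OC)OC)c3OC)C[C@@H](C)[C@H]2C)ccc1O[Li] | intermediate
17 | (−)-(7'R,8R,8'R)-4,4'-dihydroxy-3,3',5-trimethoxy-2,7'-cyclolignan = (6R,7R,8R)-8-(4-hydroxy-3-methoxyphenyl)-1,3-dimethoxy-6,7-dimethyl-5,6,7,8-tetrahydronaphthalen-2-ol | COc1cc([C@@H]2c3c(cc(OC)c(O)c3OC)C[C@@H](C)[C@H]2C)ccc1O | target

## Step count and risks
Total step count: 7. Longest linear sequence: 7 (1 → 17). Both aryl bromides enter as bought and no protecting group is used.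

**Step 2 (the new reaction).** The risks are uncatalysed aminolysis that lowers the ee, and slow turnover once the product acid builds up.
The fallback sets out from 2 and comes back at 3, using known chemistry only.
- Methanolysis of 2 (MeOH 10 equiv, hydroquinine or hydroquinidine anthraquinone-1,4-diyl diether 10 mol %, Et2O, −20 °C) is established on this anhydride with high ee. With the appropriate catalyst of the pair, it gives the hemiester (2R,3S)-4-methoxy-2,3-dimethyl-4-oxobutanoic acid F1.
- MeNHOMe·HCl and i-PrMgCl (THF, −20 °C) give chloromagnesium methoxy(methyl)amide F2. This converts the ester of F1 into the Weinreb amide while the acid is masked as its magnesium carboxylate, giving 3.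
- Cost: one more step.

**Step 6.** The risks are poor formation or solubility of the unprotected dianion, enolisation of the α-branched aldehyde by the aryllithium, and sluggish ionisation in a medium that contains THF.
The fallback sets out from 10 and comes back at 14. It gives up the unprotected dianion and the one-flask ionisation in favour of a protected, stepwise sequence.
- Commercial 1-(benzyloxy)-4-bromo-2-methoxybenzene and Mg give 4-(benzyloxy)-3-methoxyphenylmagnesium bromide F3, a less basic nucleophile.
- F3 adds to 10 (THF, −40 °C) to give the isolable carbinol (2R,3R)-1-[4-(benzyloxy)-3-methoxyphenyl]-4-(3,5-dimethoxyphenyl)-2,3-dimethylbutan-1-ol F4.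
- CF3CO2H in CH2Cl2 at 0 °C closes ring C to (1R,2R,3R)-1-[4-(benzyloxy)-3-methoxyphenyl]-6,8-dimethoxy-2,3-dimethyl-1,2,3,4-tetrahydronaphthalene F5.
- H2 over Pd/C frees the phenol to give 14.
- Cost: two more steps.

**Step 7.** The risks are incomplete or misdirected lithiation of the phenolate, protodeboronation of the doubly ortho-substituted boronate, and over-oxidation of the electron-rich bisphenol.
The fallback sets out from 3 and comes back at 17. The C4 oxygen is carried from the start instead of being installed last.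
- Commercial 4-bromo-2,6-dimethoxyphenol is benzylated (BnBr, K2CO3, DMF) to 2-(benzyloxy)-5-bromo-1,3-dimethoxybenzene F6.
- F6 and Mg give 4-(benzyloxy)-3,5-dimethoxyphenylmagnesium bromide F7.
- Addition of F7 to 3 as in step 3 gives (2R,3S)-4-[4-(benzyloxy)-3,5-dimethoxyphenyl]-2,3-dimethyl-4-oxobutanoic acid F8.
- The ketone is now para-oxygenated, so ionic hydrogenation (Et3SiH, CF3CO2H, rt) takes it to the methylene and spares the benzyl ether. This gives (2R,3R)-4-[4-(benzyloxy)-3,5-dimethoxyphenyl]-2,3-dimethylbutanoic acid F9.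
- 1,1'-Carbonyldiimidazole gives 1-{(2R,3R)-4-[4-(benzyloxy)-3,5-dimethoxyphenyl]-2,3-dimethylbutanoyl}imidazole F10, and i-Bu2AlH at −78 °C gives (2R,3R)-4-[4-(benzyloxy)-3,5-dimethoxyphenyl]-2,3-dimethylbutanal F11.
- Addition of 12 gives (2R,3R)-4-[4-(benzyloxy)-3,5-dimethoxyphenyl]-1-(4-hydroxy-3-methoxyphenyl)-2,3-dimethylbutan-1-ol F12.
- CF3CO2H cyclises F12 as in step 6 to 4-[(1R,2R,3R)-7-(benzyloxy)-6,8-dimethoxy-2,3-dimethyl-1,2,3,4-tetrahydronaphthalen-1-yl]-2-methoxyphenol F13.
- H2 over Pd/C gives 17.
- Cost: the same number of steps from 3, plus the benzylation.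

Further compounds
F1 | step 2 | (2R,3S)-4-methoxy-2,3-dimethyl-4-oxobutanoic acid | COC(=O)[C@@H](C)[C@H](C(=O)O)C
F2 | step 2 | chloromagnesium methoxy(methyl)amide | CON(C)[Mg]Cl
F3 | step 6 | 4-(benzyloxy)-3-methoxyphenylmagnesium bromide | COc1cc([Mg]Br)ccc1OCc1ccccc1
F4 | step 6 | (2R,3R)-1-[4-(benzyloxy)-3-methoxyphenyl]-4-(3,5-dimethoxyphenyl)-2,3-dimethylbutan-1-ol, both C1 epimers | COc1cc(cc(OC)c1)C[C@@H](C)[C@H](C(O)c1ccc(OCc2ccccc2)c(OC)c1)C
F5 | step 6 | (1R,2R,3R)-1-[4-(benzyloxy)-3-methoxyphenyl]-6,8-dimethoxy-2,3-dimethyl-1,2,3,4-tetrahydronaphthalene | COc1cc([C@@H]2c3c(cc(OC)cc3OC)C[C@@H](C)[C@H]2C)ccc1OCc1ccccc1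
F6 | step 7 | 2-(benzyloxy)-5-bromo-1,3-dimethoxybenzene | COc1cc(Br)cc(OC)c1OCc1ccccc1
F7 | step 7 | 4-(benzyloxy)-3,5-dimethoxyphenylmagnesium bromide | COc1cc([Mg]Br)cc(OC)c1OCc1ccccc1
F8 | step 7 | (2R,3S)-4-[4-(benzyloxy)-3,5-dimethoxyphenyl]-2,3-dimethyl-4-oxobutanoic acid | COc1cc(cc(OC)c1OCc1ccccc1)C(=O)[C@@H](C)[C@H](C(=O)O)C
F9 | step 7 | (2R,3R)-4-[4-(benzyloxy)-3,5-dimethoxyphenyl]-2,3-dimethylbutanoic acid | COc1cc(cc(OC)c1OCc1ccccc1)C[C@@H](C)[C@H](C(=O)O)C
F10 | step 7 | 1-{(2R,3R)-4-[4-(benzyloxy)-3,5-dimethoxyphenyl]-2,3-dimethylbutanoyl}imidazole | COc1cc(cc(OC)c1OCc1ccccc1)C[C@@H](C)[C@H](C(=O)n1ccnc1)C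
F11 | step 7 | (2R,3R)-4-[4-(benzyloxy)-3,5-dimethoxyphenyl]-2,3-dimethylbutanal | COc1cc(cc(OC)c1OCc1ccccc1)C[C@@H](C)[C@H](C=O)C
F12 | step 7 | (2R,3R)-4-[4-(benzyloxy)-3,5-dimethoxyphenyl]-1-(4-hydroxy-3-methoxyphenyl)-2,3-dimethylbutan-1-ol, both C1 epimers | COc1cc(cc(OC)c1OCc1ccccc1)C[C@@H](C)[C@H](C(O)c1ccc(O)c(OC)c1)C
F13 | step 7 | 4-[(1R,2R,3R)-7-(benzyloxy)-6,8-dimethoxy-2,3-dimethyl-1,2,3,4-tetrahydronaphthalen-1-yl]-2-methoxyphenol | COc1cc([C@@H]2c3c(cc(OC)c(OCc4ccccc4)c3OC)C[C@@H](C)[C@H]2C)ccc1O
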